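**Plan**

- Retrosynthesis first cuts the two aryl–CH2 bonds C6–C1'' and C8–C1'' of the prenyl groups, then the two C–I bonds, then ring C (O1–C2 and C3–OH), and last the Cα=Cβ bond of a chalcone (C2–C3 of the flavonol).
- Enabling feature: C6 and C8 are the only CH positions of ring A. Each is ortho or para to the C5 hydroxyl and ortho to the C7 methoxy oxygen, so both are iodinated in one operation; because they carry the same prenyl group, one twofold coupling serves both.
- Forward: rings A and B are bought (acetophenone 3, isovanillin 1) and joined by Claisen–Schmidt condensation. Ring C closes by Algar–Flynn–Oyamada oxidation, debenzylation frees 5-OH for the twofold iodination, and MOM capping, twofold Negishi prenylation and acid deprotection follow.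
- Stereochemistry: the target has no stereocentre and no stereogenic double bond. The transient elements (E-chalcone, racemic dihydroflavonol) are erased on oxidation to the flavonol.

Key step: step 9

Remark: racemic compounds (6 and the fallback epoxide) are drawn as one enantiomer. The prenylzinc bromide solution 12 is titrated and stored, so it is treated as a prepared reagent with its own step. In the twofold steps 6, 7 and 9 two equivalents of the reagent end up in the product, and both are entered.

**Route**

Step 1
Reactants: 1 isovanillin (3-hydroxy-4-methoxybenzaldehyde)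
Product: 2 4-methoxy-3-(methoxymethoxy)benzaldehyde
Conditions: MOMCl (1.3 equiv), K2CO3, acetone, 0 °C to rt
Reagents that add atoms: chloromethyl methyl ether, COCCl
Why: Williamson-type O-alkylation of the phenoxide by the reactive chloromethyl ether; the aldehyde is inert to K2CO3 in acetone and the MOM ether should survive the later alkaline aldol and peroxide steps.

Step 2
Reactants: 3 2',6'-dihydroxy-4'-methoxyacetophenone
Product: 4 1-[2-(benzyloxy)-6-hydroxy-4-methoxyphenyl]ethan-1-one
Conditions: BnBr (1.05 equiv), K2CO3, acetone, reflux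
Reagents that add atoms: benzyl bromide, BrCc1ccccc1
Why: Williamson ether synthesis; after the first benzylation the remaining hydroxyl is held in a hydrogen bond to the acetyl carbonyl and is much less nucleophilic, so one equivalent of benzyl bromide should stop at the mono-ether.

Step 3
Reactants: 2 4-methoxy-3-(methoxymethoxy)benzaldehyde; 4 1-[2-(benzyloxy)-6-hydroxy-4-methoxyphenyl]ethan-1-one
Product: 5 (E)-1-[2-(benzyloxy)-6-hydroxy-4-methoxyphenyl]-3-[4-methoxy-3-(methoxymethoxy)phenyl]prop-2-en-1-one
Conditions: KOH (50% aq.), EtOH, rt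
Reagents that add atoms: none
Why: Claisen–Schmidt condensation, in which the acetophenone enolate adds to the non-enolisable aldehyde and E1cB dehydration gives the conjugated E-enone under thermodynamic control; MOM and benzyl ethers are stable to base.

Step 4
Reactants: 5 (E)-1-[2-(benzyloxy)-6-hydroxy-4-methoxyphenyl]-3-[4-methoxy-3-(methoxymethoxy)phenyl]prop-2-en-1-one
Product: 7 5-(benzyloxy)-3-hydroxy-7-methoxy-2-[4-methoxy-3-(methoxymethoxy)phenyl]-4H-chromen-4-one, via racemic trans-dihydroflavonol 6 (not isolated)
Conditions: 30% aq. H2O2, aq. NaOH, MeOH, 0 °C to rt; then AcOH to pH 6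
Reagents that add atoms: hydrogen peroxide, OO
Why: Algar–Flynn–Oyamada reaction, in which alkaline hydroperoxide oxidises the enone while the 2'-phenoxide closes ring C at the β-carbon to give dihydroflavonol 6, which further peroxide dehydrogenates to the flavonol; the reaction is in routine use for 2'-hydroxy-6'-alkoxychalcones carrying benzyl or MOM ethers.

Step 5
Reactants: 7 5-(benzyloxy)-3-hydroxy-7-methoxy-2-[4-methoxy-3-(methoxymethoxy)phenyl]-4H-chromen-4-one
Product: 8 3,5-dihydroxy-7-methoxy-2-[4-methoxy-3-(methoxymethoxy)phenyl]-4H-chromen-4-one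
Conditions: H2 (1 atm), 10% Pd/C, EtOAc–MeOH, rt
Reagents that add atoms: none
Why: Hydrogenolysis of a benzyl aryl ether; the fully substituted vinylogous-ester C2=C3 bond, the aryl MOM ether and the methyl ethers are not reduced at 1 atm and rt, and neither iodine nor a prenyl olefin is present yet.

Step 6
Reactants: 8 3,5-dihydroxy-7-methoxy-2-[4-methoxy-3-(methoxymethoxy)phenyl]-4H-chromen-4-one
Product: 9 3,5-dihydroxy-6,8-diiodo-7-methoxy-2-[4-methoxy-3-(methoxymethoxy)phenyl]-4H-chromen-4-one
Conditions: NIS (2.3 equiv), DMF, 0 °C to rt, dark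
Reagents that add atoms: N-iodosuccinimide (first equivalent), O=C1CCC(=O)N1I; N-iodosuccinimide (second equivalent), O=C1CCC(=O)N1I
Why: Electrophilic aromatic iodination, one equivalent of NIS per position; the free 5-OH activates C6 (ortho) and C8 (para), both also ortho to the 7-methoxy group, so ring A should react well ahead of the ether-only ring B under neutral conditions that spare the MOM ether.

Step 7
Reactants: 9 3,5-dihydroxy-6,8-diiodo-7-methoxy-2-[4-methoxy-3-(methoxymethoxy)phenyl]-4H-chromen-4-one
Product: 10 6,8-diiodo-7-methoxy-3,5-bis(methoxymethoxy)-2-[4-methoxy-3-(methoxymethoxy)phenyl]-4H-chromen-4-one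
Conditions: NaH (3 equiv), MOMCl (3 equiv), DMF, 0 °C to rt
Reagents that add atoms: chloromethyl methyl ether (first equivalent), COCCl; chloromethyl methyl ether (second equivalent), COCCl
Why: O-alkylation of the sodium salts of the 3-enol and the 5-phenol, one MOMCl per oxygen; NaH in DMF breaks the hydrogen bond between 5-OH and the C4 carbonyl, and the small, reactive electrophile can reach the oxygen next to iodine.

Step 8
Reactants: 11 prenyl bromide (1-bromo-3-methylbut-2-ene)
Product: 12 prenylzinc bromide (THF solution, titrated)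
Conditions: Zn dust (1.5 equiv), LiCl (1.1 equiv), THF, 0 °C to rt, slow addition of 11
Reagents that add atoms: zinc, [Zn]
Why: Direct oxidative insertion of zinc metal into the allylic C–Br bond, with LiCl keeping the organozinc in solution; slow addition in the cold suppresses Wurtz homocoupling.

Step 9
Reactants: 10 6,8-diiodo-7-methoxy-3,5-bis(methoxymethoxy)-2-[4-methoxy-3-(methoxymethoxy)phenyl]-4H-chromen-4-one; 12 prenylzinc bromide (first equivalent, for one C–I bond)
Product: 13 7-methoxy-3,5-bis(methoxymethoxy)-2-[4-methoxy-3-(methoxymethoxy)phenyl]-6,8-bis(3-methylbut-2-en-1-yl)-4H-chromen-4-one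
Conditions: Pd(OAc)2 (5 mol %), CPhos (2-dicyclohexylphosphino-2',6'-bis(dimethylamino)biphenyl, 10 mol %), 12 (3 equiv in all, added dropwise; two are incorporated), THF, rt
Reagents that add atoms: prenylzinc bromide (second equivalent of 12, for the other C–I bond), CC(C)=CC[Zn]Br
Why: Zerovalent palladium, formed from Pd(OAc)2 and CPhos by reduction with the organozinc, inserts into the C6–I and C8–I bonds in turn; at each site one equivalent of 12 transmetalates to an aryl(allyl) complex of divalent palladium, and reductive elimination from the form bound through the unsubstituted CH2 terminus makes the aryl–CH2 bond, so two equivalents of 12 are consumed and two prenyl groups are installed. The closest known reaction type is the linear-selective Negishi coupling of allylic zinc halides with aryl halides under bulky biarylphosphine catalysis. No ring closes and no stereocentre forms. The step needs linear (α) over branched 1,1-dimethylallyl (γ) coupling, which is secured by CPhos together with the two ortho substituents at each site (5-OMOM and 7-OMe at C6, 7-OMe and O1 at C8); these disfavour palladium at the tertiary terminus and speed reductive elimination. It also needs coupling to outrun carbonyl addition: the C4 carbonyl is a vinylogous ester shielded by the 5-OMOM group and is a poor electrophile, and dropwise addition keeps the organozinc concentration low. All three hydroxyls are capped as MOM ethers so that no acidic proton quenches the reagent.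

Step 10
Reactants: 13 7-methoxy-3,5-bis(methoxymethoxy)-2-[4-methoxy-3-(methoxymethoxy)phenyl]-6,8-bis(3-methylbut-2-en-1-yl)-4H-chromen-4-one
Product: 14 3,5-dihydroxy-2-(3-hydroxy-4-methoxyphenyl)-7-methoxy-6,8-bis(3-methylbut-2-en-1-yl)-4H-chromen-4-one (CNP0261856.0)
Conditions: HCl (1.25 M in MeOH), MeOH–THF, rt
Reagents that add atoms: none
Why: Acid-catalysed methanolysis of the three MOM acetals; dilute acid at rt is the usual way to unmask prenylated flavonoids and should be mild enough to avoid addition of the 5-OH to the neighbouring C6 prenyl olefin.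

**Compound list**

1 | isovanillin (3-hydroxy-4-methoxybenzaldehyde) | COc1ccc(C=O)cc1O | starting material
2 | 4-methoxy-3-(methoxymethoxy)benzaldehyde | COCOc1cc(C=O)ccc1OC | intermediate
3 | 2',6'-dihydroxy-4'-methoxyacetophenone | CC(=O)c1c(O)cc(OC)cc1O | starting material
4 | 1-[2-(benzyloxy)-6-hydroxy-4-methoxyphenyl]ethan-1-one | CC(=O)c1c(O)cc(OC)cc1OCc2ccccc2 | intermediate
5 | (E)-1-[2-(benzyloxy)-6-hydroxy-4-methoxyphenyl]-3-[4-methoxy-3-(methoxymethoxy)phenyl]prop-2-en-1-one | COCOc1cc(/C=C/C(=O)c2c(O)cc(OC)cc2OCc3ccccc3)ccc1OC | intermediate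
6 | racemic trans-5-(benzyloxy)-3-hydroxy-7-methoxy-2-[4-methoxy-3-(methoxymethoxy)phenyl]chroman-4-one (dihydroflavonol, one enantiomer drawn) | COCOc1cc([C@@H]2[C@@H](O)C(=O)c3c(OCc4ccccc4)cc(OC)cc3O2)ccc1OC | intermediate (not isolated)
7 | 5-(benzyloxy)-3-hydroxy-7-methoxy-2-[4-methoxy-3-(methoxymethoxy)phenyl]-4H-chromen-4-one | COCOc1cc(-c2oc3cc(OC)cc(OCc4ccccc4)c3c(=O)c2O)ccc1OC | intermediate
8 | 3,5-dihydroxy-7-methoxy-2-[4-methoxy-3-(methoxymethoxy)phenyl]-4H-chromen-4-one | COCOc1cc(-c2oc3cc(OC)cc(O)c3c(=O)c2O)ccc1OC | intermediate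
9 | 3,5-dihydroxy-6,8-diiodo-7-methoxy-2-[4-methoxy-3-(methoxymethoxy)phenyl]-4H-chromen-4-one | COCOc1cc(-c2oc3c(I)c(OC)c(I)c(O)c3c(=O)c2O)ccc1OC | intermediate
10 | 6,8-diiodo-7-methoxy-3,5-bis(methoxymethoxy)-2-[4-methoxy-3-(methoxymethoxy)phenyl]-4H-chromen-4-one | COCOc1cc(-c2oc3c(I)c(OC)c(I)c(OCOC)c3c(=O)c2OCOC)ccc1OC | intermediate
11 | prenyl bromide (1-bromo-3-methylbut-2-ene) | CC(C)=CCBr | starting material
12 | prenylzinc bromide | CC(C)=CC[Zn]Br | intermediate
13 | 7-methoxy-3,5-bis(methoxymethoxy)-2-[4-methoxy-3-(methoxymethoxy)phenyl]-6,8-bis(3-methylbut-2-en-1-yl)-4H-chromen-4-one | COCOc1cc(-c2oc3c(CC=C(C)C)c(OC)c(CC=C(C)C)c(OCOC)c3c(=O)c2OCOC)ccc1OC | intermediate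
14 | 3,5-dihydroxy-2-(3-hydroxy-4-methoxyphenyl)-7-methoxy-6,8-bis(3-methylbut-2-en-1-yl)-4H-chromen-4-one | COc1ccc(-c2oc3c(CC=C(C)C)c(OC)c(CC=C(C)C)c(O)c3c(=O)c2O)cc1O | target

**Step count**

Total: 10 steps. Longest linear sequence: 8 steps (step 1 or 2, then steps 3, 4, 5, 6, 7, 9 and 10).

**Steps most likely to fail**

1. Step 9 (twofold Negishi prenylation). The second coupling may stall at a mono-prenylated iodide, protodeiodination may compete, bonding through the tertiary allyl terminus may give the branched isomer at these crowded sites, or the allylic zinc reagent may add to the C4 carbonyl. Fallback: starting from 10, a twofold Stille coupling with allyltributylstannane (Pd(PPh3)4, DMF, 90 °C) should give 6,8-diallyl-7-methoxy-3,5-bis(methoxymethoxy)-2-[4-methoxy-3-(methoxymethoxy)phenyl]-4H-chromen-4-one F1. Twofold olefin cross-metathesis of this with excess 2-methyl-2-butene (second-generation Grubbs catalyst, CH2Cl2, 40 °C) converts each allyl into a prenyl group and returns to the route at 13.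

2. Step 4 (Algar–Flynn–Oyamada oxidation). With a 6'-alkoxy group the phenoxide may close at the α-carbon instead, diverting material to the aurone, and the electron-rich product may be over-oxidised by peroxide. Fallback: starting from 5, oxidative cyclisation with I2 in pyridine at 100 °C (conditions that spare the MOM ether) should give 5-(benzyloxy)-7-methoxy-2-[4-methoxy-3-(methoxymethoxy)phenyl]-4H-chromen-4-one F2. Epoxidation of its C2=C3 bond with dimethyldioxirane (acetone–CH2Cl2, 0 °C) gives the racemic 2,3-epoxide of that flavone F3, and catalytic p-toluenesulfonic acid in CH2Cl2 opens the epoxide at C2 and tautomerises it to the 3-hydroxyflavone, coming back at 7.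

3. Step 6 (twofold iodination). Iodination may stop after C6, or the electrophile may attack the free 3-hydroxy enol at C2 and oxidise ring C. Fallback: starting from 8, the non-chelated 3-OH is masked first (MOMCl 1.1 equiv, K2CO3, acetone, rt; the hydrogen-bonded 5-OH stays free) to give 5-hydroxy-7-methoxy-3-(methoxymethoxy)-2-[4-methoxy-3-(methoxymethoxy)phenyl]-4H-chromen-4-one F4. Iodination with NIS (2.5 equiv, DMF, rt to 40 °C) then gives 5-hydroxy-6,8-diiodo-7-methoxy-3-(methoxymethoxy)-2-[4-methoxy-3-(methoxymethoxy)phenyl]-4H-chromen-4-one F5, and NaH with MOMCl in DMF caps the 5-OH, rejoining the route at 10.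

**Further compounds**

F1 | step 9 | 6,8-diallyl-7-methoxy-3,5-bis(methoxymethoxy)-2-[4-methoxy-3-(methoxymethoxy)phenyl]-4H-chromen-4-one | COCOc1cc(-c2oc3c(CC=C)c(OC)c(CC=C)c(OCOC)c3c(=O)c2OCOC)ccc1OC
F2 | step 4 | 5-(benzyloxy)-7-methoxy-2-[4-methoxy-3-(methoxymethoxy)phenyl]-4H-chromen-4-one | COCOc1cc(-c2cc(=O)c3c(OCc4ccccc4)cc(OC)cc3o2)ccc1OC
F3 | step 4 | racemic 2,3-epoxide of F2 (cis-fused, one enantiomer drawn) | O=C1c2c(OCc3ccccc3)cc(OC)cc2O[C@]2(c3ccc(OC)c(OCOC)c3)O[C@H]12
F4 | step 6 | 5-hydroxy-7-methoxy-3-(methoxymethoxy)-2-[4-methoxy-3-(methoxymethoxy)phenyl]-4H-chromen-4-one | COCOc1cc(-c2oc3cc(OC)cc(O)c3c(=O)c2OCOC)ccc1OC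
F5 | step 6 | 5-hydroxy-6,8-diiodo-7-methoxy-3-(methoxymethoxy)-2-[4-methoxy-3-(methoxymethoxy)phenyl]-4H-chromen-4-one | COCOc1cc(-c2oc3c(I)c(OC)c(I)c(O)c3c(=O)c2OCOC)ccc1OC
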